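**Retrosynthetic overview** (ring atoms C1–C6 numbered as in cyclohex-2-ene-1,4,5-triol; C2' is the side-chain carbinol)

- The target is cut at C4–C5, the ring cis-glycol, by a reductive pinacol transform. This gives a (Z)-γ-hydroxy-enal/δ-hydroxy-aldehyde, which is stored as a spiro bis-lactol. That comes from acetal hydrolysis and Lindlar reduction of an alkynyl carbinol, made by axial acetylide addition to a 2-methoxyoxan-4-one, itself from a catalytic asymmetric hetero-Diels–Alder reaction of (Z)-hexadec-9-enal.
- Enabling feature: C4 and C5 are adjacent secondary carbinols, i.e. two aldehyde carbons of like (acceptor) polarity. The cis C2=C3 bond lets the C1 oxygen reach C4 as a 2,5-dihydrofuran-2-ol, and the C2' oxygen reaches C5 as an oxan-2-ol. The open precursor therefore exists as a 1,8-dioxaspiro[4.5]decene bis-hemiacetal, spiro at C1, which holds the Z geometry and cannot aromatise.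
- Stereochemistry: C2' is set by catalysis (step 1). C1 is relayed from C2' through the oxanone chair (step 2). C4 and C5 are relayed from C1 in the ring closure (step 5).
- Ring order: oxane (step 1, temporary), then dihydrofuranol (step 4, temporary), then the cyclohexene (step 5), the only ring of the skeleton, closed last while both temporary rings open.

Key step: step 5

Remark: the antipode of the Cr(III)–salen catalyst is the one that gives the (S)-carbinol carbon, to be fixed by one correlation experiment; the acetal and lactol carbons carry no stereochemical information for the target.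

**Step 1**
Reactants: 1 (9Z)-hexadec-9-enal; 2 (E)-1-methoxy-3-(trimethylsilyloxy)buta-1,3-diene
Product: 4 (2S,6S)-2-methoxy-6-[(8Z)-pentadec-8-en-1-yl]oxan-4-one, via silyl enol ether cycloadduct 3 (not isolated)
Conditions: chiral (salen)Cr(III)BF4 (3 mol %), 4 Å MS, t-BuOMe, −30 °C; then Et3N (cat.), MeOH, 0 °C
Reagents that add atoms: none
Why: Lewis-acid-catalysed hetero-Diels–Alder reaction of an aldehyde with a 1-methoxy-3-silyloxydiene, in which the chiral Cr(III)–salen complex binds the aldehyde and blocks one carbonyl face so that the carbinol carbon is set (S) by catalyst control, the concerted endo mode should place the methoxy group cis to the chain, and buffered methanolysis of the silyl enol ether should release the β-methoxy ketone without β-elimination of methanol.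

**Step 2**
Reactants: 4 (2S,6S)-2-methoxy-6-[(8Z)-pentadec-8-en-1-yl]oxan-4-one; 5 3,3-diethoxyprop-1-yne
Product: 7 (2S,4R,6S)-4-(3,3-diethoxyprop-1-yn-1-yl)-2-methoxy-6-[(8Z)-pentadec-8-en-1-yl]oxan-4-ol, via lithium acetylide 6 (not isolated)
Conditions: 5, n-BuLi, THF, −78 °C; then 4, −78 °C; sat. aq NH4Cl
Reagents that add atoms: none
Why: 1,2-addition of a lithium acetylide to a conformationally locked oxan-4-one, where with methoxy and chain both equatorial the slim sp nucleophile should enter axially (torsional control, no syn-axial substituent), so the alkynyl group ends axial and the new tertiary OH equatorial and cis to the chain, which relays the (6S) centre to the (4R) carbinol, while at −78 °C addition should outrun enolisation of the β-alkoxy ketone.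

**Step 3**
Reactants: 7 (2S,4R,6S)-4-(3,3-diethoxyprop-1-yn-1-yl)-2-methoxy-6-[(8Z)-pentadec-8-en-1-yl]oxan-4-ol
Product: 8 (2S,4R,6S)-4-[(1Z)-3,3-diethoxyprop-1-en-1-yl]-2-methoxy-6-[(8Z)-pentadec-8-en-1-yl]oxan-4-ol
Conditions: H2 (1 atm), Pd/CaCO3–Pb (Lindlar), quinoline, EtOAc, rt, stopped after 1 equiv H2
Reagents that add atoms: none
Why: Lindlar semihydrogenation, in which syn delivery of hydrogen on the poisoned palladium surface gives the (Z)-alkene and the alkyne binds far more strongly than the isolated chain alkene or the product alkene, so reduction should stop at the alkene stage.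

**Step 4**
Reactants: 8 (2S,4R,6S)-4-[(1Z)-3,3-diethoxyprop-1-en-1-yl]-2-methoxy-6-[(8Z)-pentadec-8-en-1-yl]oxan-4-ol
Product: 9 (5R,9S)-9-[(8Z)-pentadec-8-en-1-yl]-1,8-dioxaspiro[4.5]dec-3-ene-2,7-diol (lactol epimers)
Conditions: 1 M aq HCl/THF (1:4), 0 °C → rt; NaHCO3
Reagents that add atoms: water, O
Why: acid-catalysed acetal hydrolysis, in which the oxocarbenium ion from the diethyl acetal is trapped by the cis-disposed tertiary hydroxyl to give the 2,5-dihydrofuran-2-ol (Z geometry locked, no aromatisation because its C5 is quaternary) and the methyl 2-deoxyglycoside-type acetal hydrolyses under the same mild conditions to the oxan-2-ol, no stereocentre of the target being touched.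

**Step 5**
Reactants: 9 (5R,9S)-9-[(8Z)-pentadec-8-en-1-yl]-1,8-dioxaspiro[4.5]dec-3-ene-2,7-diol
Product: 11 (1R,4R,5S)-1-[(2S,10Z)-2-hydroxyheptadec-10-en-1-yl]cyclohex-2-ene-1,4,5-triol, via open-chain dihydroxy dialdehyde 10 (not isolated)
Conditions: SmI2 (0.1 M in THF, 4 equiv), t-BuOH (2 equiv), THF (5 mM in 9, slow addition), 0 °C → rt; then aq NaHCO3
Reagents that add atoms: none
Why: Ring–chain tautomerism of both lactols exposes dihydroxy dialdehyde 10; single-electron transfer from SmI2 to the more easily reduced (Z)-enal gives a Sm(III)-bound ketyl that adds through its carbonyl carbon C4 to the Sm(III)-activated C5 aldehyde (or combines with the C5 ketyl), and a second electron and protonation deliver the glycol. The closest known reaction type is the SmI2-mediated intramolecular pinacol coupling of 1,6-dialdehydes to cis-cyclohexane-1,2-diols, together with low-valent-metal pinacol ring closures between an enal and an aldehyde. The cyclohexene is closed by C4–C5 bond formation in a 6-exo-trig radical addition to the C5 carbonyl, with the cis C2=C3 bond already inside the forming ring, while the two temporary O-heterocycles are opened in the same operation. C4 and C5 should be set cis to each other because one Sm(III) bridges both carbinol oxygens in the closing transition state, and cis to the C1 hydroxyl because this free tertiary OH chelates the same samarium to the C5 oxygen (1,3-diaxial on a half-chair with the large side chain pseudo-equatorial), so C1 relays its configuration to both new centres. The step needs coupling at C4 and not at the γ-carbon C2, and tolerance of the isolated (Z)-alkene: the first is secured by ring size (C2–C5 coupling would give a cyclobutane), the second by the inertness of unactivated alkenes to SmI2, and the enal geometry is held by the lactol until the moment of reaction.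

**Compound list**

1 | (9Z)-hexadec-9-enal | CCCCCC/C=C\CCCCCCCC=O | starting material
2 | (E)-1-methoxy-3-(trimethylsilyloxy)buta-1,3-diene | CO/C=C/C(=C)O[Si](C)(C)C | starting material
3 | (2S,6S)-6-methoxy-2-[(8Z)-pentadec-8-en-1-yl]-4-(trimethylsilyloxy)-3,6-dihydro-2H-pyran | CCCCCC/C=C\CCCCCCC[C@H]1CC(O[Si](C)(C)C)=C[C@@H](OC)O1 | intermediate
4 | (2S,6S)-2-methoxy-6-[(8Z)-pentadec-8-en-1-yl]oxan-4-one | CCCCCC/C=C\CCCCCCC[C@H]1CC(=O)C[C@@H](OC)O1 | intermediate
5 | 3,3-diethoxyprop-1-yne | C#CC(OCC)OCC | starting material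
6 | lithium 3,3-diethoxyprop-1-yn-1-ide | [Li]C#CC(OCC)OCC | intermediate
7 | (2S,4R,6S)-4-(3,3-diethoxyprop-1-yn-1-yl)-2-methoxy-6-[(8Z)-pentadec-8-en-1-yl]oxan-4-ol | CCCCCC/C=C\CCCCCCC[C@H]1C[C@](O)(C#CC(OCC)OCC)C[C@@H](OC)O1 | intermediate
8 | (2S,4R,6S)-4-[(1Z)-3,3-diethoxyprop-1-en-1-yl]-2-methoxy-6-[(8Z)-pentadec-8-en-1-yl]oxan-4-ol | CCCCCC/C=C\CCCCCCC[C@H]1C[C@](O)(/C=C\C(OCC)OCC)C[C@@H](OC)O1 | intermediate
9 | (5R,9S)-9-[(8Z)-pentadec-8-en-1-yl]-1,8-dioxaspiro[4.5]dec-3-ene-2,7-diol (epimers at C2 and C7) | CCCCCC/C=C\CCCCCCC[C@H]1C[C@]2(C=CC(O)O2)CC(O)O1 | intermediate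
10 | (2Z,4R,6S,14Z)-4,6-dihydroxy-4-(2-oxoethyl)henicosa-2,14-dienal | CCCCCC/C=C\CCCCCCC[C@H](O)C[C@@](O)(CC=O)/C=C\C=O | intermediate
11 | (1R,4R,5S)-1-[(2S,10Z)-2-hydroxyheptadec-10-en-1-yl]cyclohex-2-ene-1,4,5-triol | CCCCCC/C=C\CCCCCCC[C@H](O)C[C@]1(O)C=C[C@@H](O)[C@@H](O)C1 | target

**Step count and risks**

Total step count: 5. Longest linear sequence: 5 steps (from 1).

Steps most likely to fail:

1. Step 5 (key step). What may go wrong: over-reduction of the enal ketyl to a dienolate with reductive loss of the γ-oxygen at C1; simple reduction of one masked aldehyde because the two lactols open at different rates; or imperfect facial control relative to C1. Fallback (ring closure by olefin metathesis across C2=C3, with the glycol set by reagent control): it sets out from ketone 4. Axial addition of ethynylmagnesium bromide (THF, −78 → 0 °C) should give (2S,4R,6S)-4-ethynyl-2-methoxy-6-[(8Z)-pentadec-8-en-1-yl]oxan-4-ol F1. Lindlar semihydrogenation should give (2S,4R,6S)-4-ethenyl-2-methoxy-6-[(8Z)-pentadec-8-en-1-yl]oxan-4-ol F2, and dilute aqueous acid the lactol (4R,6S)-4-ethenyl-6-[(8Z)-pentadec-8-en-1-yl]oxane-2,4-diol F3. Reagent-controlled anti-selective allylboration of the open form of F3 with (E)-3-[(diisopropylamino)dimethylsilyl]allyl-diisopinocampheylborane (antipode chosen for the 4S carbinol) should give the β-hydroxy allylsilane (3R,4S,6R,8S,16Z)-3-[(diisopropylamino)dimethylsilyl]-6-ethenyltricosa-1,16-diene-4,6,8-triol F4. Its C–Si bond is oxidised with retention (Tamao–Fleming: KF, KHCO3, H2O2) to (3R,4S,6R,8S,16Z)-6-ethenyltricosa-1,16-diene-3,4,6,8-tetrol F5. Ring-closing metathesis (second-generation Ru carbene catalyst, dilute CH2Cl2, 40 °C) between the two vinyl groups, both allylic alcohols and far more reactive than the internal chain alkene, then closes the cyclohexene and comes back to the route at 11.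

2. Step 4. What may go wrong: acid-promoted Z-to-E isomerisation of the unmasked enal (the E isomer cannot lactolise); conjugate addition of water or of the C2' hydroxyl to the enal; or β-elimination of the C1 oxygen from the β-oxy aldehyde while the glycoside is hydrolysed. Fallback (C4 carried at the carboxylic-acid level in an acid-stable butenolide and reduced last): it sets out from ketone 4. Addition of lithium ethyl propiolate (ethyl propiolate, LiHMDS, THF, −78 °C) should give ethyl 3-[(2S,4R,6S)-4-hydroxy-2-methoxy-6-[(8Z)-pentadec-8-en-1-yl]oxan-4-yl]prop-2-ynoate F6. Lindlar semihydrogenation gives ethyl (2Z)-3-[(2S,4R,6S)-4-hydroxy-2-methoxy-6-[(8Z)-pentadec-8-en-1-yl]oxan-4-yl]prop-2-enoate F7, which should lactonise on standing or with a trace of acid to (5R,7S,9S)-7-methoxy-9-[(8Z)-pentadec-8-en-1-yl]-1,8-dioxaspiro[4.5]dec-3-en-2-one F8. Aqueous acid then cleaves only the methyl acetal to (5R,9S)-7-hydroxy-9-[(8Z)-pentadec-8-en-1-yl]-1,8-dioxaspiro[4.5]dec-3-en-2-one F9. DIBAL-H (CH2Cl2, −78 °C) reduces the butenolide carbonyl to the lactol and comes back to the route at 9, which in this way never meets acid.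

3. Step 1. What may go wrong: incomplete enantiofacial discrimination with the unbranched aldehyde, or β-elimination of methanol during desilylation. Fallback (open-chain aldol addition, cyclisation, re-addition of methanol): it sets out from 1 and 2. A BINOL–Ti(IV)-catalysed Mukaiyama aldol addition should give, after loss of the silyl group, (1E,5S,13Z)-5-hydroxy-1-methoxyicosa-1,13-dien-3-one F10. Trifluoroacetic acid cyclises this to (2S)-2-[(8Z)-pentadec-8-en-1-yl]-2,3-dihydro-4H-pyran-4-one F11. Acid-catalysed conjugate addition of methanol (CSA cat., MeOH) then gives 4 together with its acetal epimer (2R,6S)-2-methoxy-6-[(8Z)-pentadec-8-en-1-yl]oxan-4-one F12, which is separated and re-equilibrated under the same conditions. The fallback comes back to the route at 4.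

**Further compounds**

F1 | step 5 | (2S,4R,6S)-4-ethynyl-2-methoxy-6-[(8Z)-pentadec-8-en-1-yl]oxan-4-ol | CCCCCC/C=C\CCCCCCC[C@H]1C[C@](O)(C#C)C[C@@H](OC)O1
F2 | step 5 | (2S,4R,6S)-4-ethenyl-2-methoxy-6-[(8Z)-pentadec-8-en-1-yl]oxan-4-ol | CCCCCC/C=C\CCCCCCC[C@H]1C[C@](O)(C=C)C[C@@H](OC)O1
F3 | step 5 | (4R,6S)-4-ethenyl-6-[(8Z)-pentadec-8-en-1-yl]oxane-2,4-diol | CCCCCC/C=C\CCCCCCC[C@H]1C[C@](O)(C=C)CC(O)O1
F4 | step 5 | (3R,4S,6R,8S,16Z)-3-[(diisopropylamino)dimethylsilyl]-6-ethenyltricosa-1,16-diene-4,6,8-triol | CCCCCC/C=C\CCCCCCC[C@H](O)C[C@](O)(C=C)C[C@H](O)[C@H]([Si](C)(C)N(C(C)C)C(C)C)C=C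
F5 | step 5 | (3R,4S,6R,8S,16Z)-6-ethenyltricosa-1,16-diene-3,4,6,8-tetrol | CCCCCC/C=C\CCCCCCC[C@H](O)C[C@](O)(C=C)C[C@H](O)[C@H](O)C=C
F6 | step 4 | ethyl 3-[(2S,4R,6S)-4-hydroxy-2-methoxy-6-[(8Z)-pentadec-8-en-1-yl]oxan-4-yl]prop-2-ynoate | CCCCCC/C=C\CCCCCCC[C@H]1C[C@](O)(C#CC(=O)OCC)C[C@@H](OC)O1
F7 | step 4 | ethyl (2Z)-3-[(2S,4R,6S)-4-hydroxy-2-methoxy-6-[(8Z)-pentadec-8-en-1-yl]oxan-4-yl]prop-2-enoate | CCCCCC/C=C\CCCCCCC[C@H]1C[C@](O)(/C=C\C(=O)OCC)C[C@@H](OC)O1
F8 | step 4 | (5R,7S,9S)-7-methoxy-9-[(8Z)-pentadec-8-en-1-yl]-1,8-dioxaspiro[4.5]dec-3-en-2-one | CCCCCC/C=C\CCCCCCC[C@H]1C[C@]2(C=CC(=O)O2)C[C@@H](OC)O1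
F9 | step 4 | (5R,9S)-7-hydroxy-9-[(8Z)-pentadec-8-en-1-yl]-1,8-dioxaspiro[4.5]dec-3-en-2-one | CCCCCC/C=C\CCCCCCC[C@H]1C[C@]2(C=CC(=O)O2)CC(O)O1
F10 | step 1 | (1E,5S,13Z)-5-hydroxy-1-methoxyicosa-1,13-dien-3-one | CCCCCC/C=C\CCCCCCC[C@H](O)CC(=O)/C=C/OC
F11 | step 1 | (2S)-2-[(8Z)-pentadec-8-en-1-yl]-2,3-dihydro-4H-pyran-4-one | CCCCCC/C=C\CCCCCCC[C@H]1CC(=O)C=CO1
F12 | step 1 | (2R,6S)-2-methoxy-6-[(8Z)-pentadec-8-en-1-yl]oxan-4-one | CCCCCC/C=C\CCCCCCC[C@H]1CC(=O)C[C@H](OC)O1
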